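**Retrosynthetic overview**
1. Target 20 ⇐ protected angelate 17 by two end-game unmaskings: the aryl silyl ether para to the free phenol becomes the acetate, then the MOM acetal on the phenol oxygen is removed.
2. Key cut: the C3–C4 bond of the 3-acyloxy-1,5-diene side chain (carbinol C3 between the exo-methylene C2=C1H2 and C4H2–C5H=C6Me2). It is made by an enantioselective [2,3]-Wittig rearrangement of the achiral 2-arylallyl 1,1-dimethylallyl ether 13, and the lithium alkoxide is angeloylated in the same flask.
3. 13 ⇐ aryl MOM ether 10 + 2-bromoallyl ether 4 (MOM-directed ortho-metalation, Negishi coupling); 4 ⇐ 1 + 2 (Williamson).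
4. 10 ⇐ 2,4-dihydroxy-3-methylbenzaldehyde 5: 4-O-silylation, 2-O-methylation, Dakin oxidation (CHO → OH gives the oxygen that ends as the free phenol), MOM protection.
5. No ring is formed: the benzene ring is bought, and the only stereocentre (C3) arises in the key step.

Key step: step 7

Assumption: the sense of induction of the bis(oxazoline) ligand in step 7 cannot be predicted safely; the antipode that delivers the (S)-carbinol is to be fixed in a test run, both antipodes being commercial.

**Route**

Step 1
Reactants: 1 2-methylbut-3-en-2-ol; 2 2,3-dibromoprop-1-ene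
Product: 4 3-[(2-bromoprop-2-en-1-yl)oxy]-3-methylbut-1-ene, via sodium 2-methylbut-3-en-2-olate 3 (not isolated)
Conditions: NaH, THF, 0 °C; then 2, n-Bu4NI (cat.), 0 °C → rt
Reagents that add atoms: none
Why: Williamson ether synthesis, in which the tertiary alkoxide displaces the allylic bromide of 2 (SN2) while the vinylic bromide is inert, giving an ether whose tertiary carbon has no α-hydrogen.

Step 2
Reactants: 5 2,4-dihydroxy-3-methylbenzaldehyde
Product: 6 2-hydroxy-3-methyl-4-[(triisopropylsilyl)oxy]benzaldehyde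
Conditions: TIPSCl (1.05 equiv), imidazole, DMF, 0 °C
Reagents that add atoms: triisopropylsilyl chloride, CC(C)[Si](Cl)(C(C)C)C(C)C
Why: Chemoselective O-silylation, since the 4-OH is free whereas the 2-OH is hydrogen-bonded to the aldehyde and flanked by two ortho groups, so the bulky silyl chloride should react at O4 only.

Step 3
Reactants: 6 2-hydroxy-3-methyl-4-[(triisopropylsilyl)oxy]benzaldehyde
Product: 7 2-methoxy-3-methyl-4-[(triisopropylsilyl)oxy]benzaldehyde
Conditions: MeI, Ag2O, MeCN, 40 °C, dark
Reagents that add atoms: iodomethane, CI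
Why: Purdie methylation (Ag2O/MeI) alkylates the chelated phenol under non-basic conditions, so the aryl silyl ether para to the aldehyde should not be cleaved or scrambled.

Step 4
Reactants: 7 2-methoxy-3-methyl-4-[(triisopropylsilyl)oxy]benzaldehyde
Product: 9 2-methoxy-3-methyl-4-[(triisopropylsilyl)oxy]phenol, via aryl formate 8 (not isolated)
Conditions: mCPBA, CH2Cl2, 0 °C → rt; then Et3N (cat.), MeOH, rt
Reagents that add atoms: m-chloroperoxybenzoic acid, O=C(OO)c1cccc(Cl)c1
Why: Dakin-type Baeyer–Villiger oxidation, in which the electron-rich aryl group (ortho-OMe, para-OSi) migrates to give formate 8, and mild methanolysis then frees the phenol without touching the TIPS ether.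

Step 5
Reactants: 9 2-methoxy-3-methyl-4-[(triisopropylsilyl)oxy]phenol
Product: 10 [3-methoxy-4-(methoxymethoxy)-2-methylphenoxy]triisopropylsilane
Conditions: MOMCl, i-Pr2NEt, CH2Cl2, 0 °C → rt
Reagents that add atoms: chloromethyl methyl ether, COCCl
Why: Standard O-alkylation of the phenol to the MOM acetal, which is stable to organolithiums and serves as the ortho-directing group for the next step.

Step 6
Reactants: 10 [3-methoxy-4-(methoxymethoxy)-2-methylphenoxy]triisopropylsilane; 4 3-[(2-bromoprop-2-en-1-yl)oxy]-3-methylbut-1-ene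
Product: 13 {3-methoxy-4-(methoxymethoxy)-2-methyl-5-[3-(2-methylbut-3-en-2-yloxy)prop-1-en-2-yl]phenoxy}triisopropylsilane, via aryllithium 11 (not isolated), via arylzinc chloride 12 (not isolated)
Conditions: n-BuLi, THF, 0 °C; ZnCl2, THF, 0 °C → rt; then 4, Pd2(dba)3/SPhos (cat.), THF, 40 °C
Reagents that add atoms: none
Why: Directed ortho-metalation at the only free position ortho to OMOM, Li→Zn transmetalation and Negishi cross-coupling with the vinylic bromide of 4, where fast transmetalation of the arylzinc should outrun 5-exo carbopalladation onto the pendant vinyl group.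

Step 7
Reactants: 13 {3-methoxy-4-(methoxymethoxy)-2-methyl-5-[3-(2-methylbut-3-en-2-yloxy)prop-1-en-2-yl]phenoxy}triisopropylsilane; 14 angelic anhydride [(2Z)-2-methylbut-2-enoic anhydride]
Product: 17 (3S)-2-[3-methoxy-2-(methoxymethoxy)-4-methyl-5-(triisopropylsilyloxy)phenyl]-6-methylhepta-1,5-dien-3-yl (2Z)-2-methylbut-2-enoate, via lithiated ether 15 (not isolated), via lithium alkoxide 16 (not isolated)
Conditions: t-BuLi (1.3 equiv), t-Bu-box [2,2′-(propane-2,2-diyl)bis(4-tert-butyl-4,5-dihydrooxazole), (S,S) or (R,R) as fixed by the test run] (1.4 equiv), hexane, −78 °C; then 14, THF, −78 → 0 °C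
Reagents that add atoms: none
Why: Proposed new method: the bis(oxazoline)-bound tert-butyllithium, pre-complexed at the MOM and ether oxygens, removes one of the two enantiotopic allylic O–CH2 protons of 13 (the tertiary ether carbon has no α-hydrogen, so only this site can be metalated), and the α-oxy allyllithium 15 undergoes a concerted suprafacial [2,3]-sigmatropic (Wittig) shift through a five-membered envelope transition state that forms C3–C4, breaks the O–CMe2 bond and moves the double bond to CH=CMe2 before it can racemise. The closest known reaction type is the bis(oxazoline)/t-BuLi-mediated enantioselective [2,3]-Wittig rearrangement of allyl benzyl and allyl propargyl ethers, together with the racemic [2,3]-Wittig rearrangement of bis-allylic ethers, extended here to a 2-arylallyl tertiary-allyl ether. No ring is closed. The single new stereocentre C3 is controlled by the ligand (choice of enantiotopic proton, then stereospecific inversion at the lithiated carbon), so the ligand antipode fixes (S). The step needs [2,3] over [1,2] shift and deprotonation over carbolithiation of the styrene: −78 °C and the concerted path favour [2,3], while the twisted, electron-rich ortho-substituted aryl ring and the oxygen-directed metalation favour deprotonation. Lithium alkoxide 16 is the type of species known to be acylated by angelic anhydride without Z→E isomerisation, so the angelate is installed in the same flask.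

Step 8
Reactants: 17 (3S)-2-[3-methoxy-2-(methoxymethoxy)-4-methyl-5-(triisopropylsilyloxy)phenyl]-6-methylhepta-1,5-dien-3-yl (2Z)-2-methylbut-2-enoate
Product: 19 (3S)-2-[5-acetoxy-3-methoxy-2-(methoxymethoxy)-4-methylphenyl]-6-methylhepta-1,5-dien-3-yl (2Z)-2-methylbut-2-enoate, via tetrabutylammonium phenoxide 18 (not isolated)
Conditions: TBAF (1.1 equiv), THF, 0 °C; then Ac2O, 0 °C → rt
Reagents that add atoms: acetic anhydride, CC(=O)OC(C)=O
Why: Fluoride-mediated cleavage of the aryl silyl ether followed by O-acetylation of the phenoxide in the same flask, conditions to which the MOM acetal, the angelate and both alkenes should be inert.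

Step 9
Reactants: 19 (3S)-2-[5-acetoxy-3-methoxy-2-(methoxymethoxy)-4-methylphenyl]-6-methylhepta-1,5-dien-3-yl (2Z)-2-methylbut-2-enoate
Product: 20 (3S)-2-(5-acetoxy-2-hydroxy-3-methoxy-4-methylphenyl)-6-methylhepta-1,5-dien-3-yl (2Z)-2-methylbut-2-enoate
Conditions: ZnBr2, n-PrSH, CH2Cl2, 0 °C, short reaction time
Reagents that add atoms: none
Why: Lewis acid-assisted thiolysis of the MOM acetal, a fast cleavage at 0 °C without protic acid, so the aryl acetate, the allylic angelate and the alkenes should survive.

**Compound list**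
1 | 2-methylbut-3-en-2-ol | CC(C)(O)C=C | starting material
2 | 2,3-dibromoprop-1-ene | C=C(Br)CBr | starting material
3 | sodium 2-methylbut-3-en-2-olate | CC(C)([O-])C=C.[Na+] | intermediate
4 | 3-[(2-bromoprop-2-en-1-yl)oxy]-3-methylbut-1-ene | C=C(Br)COC(C)(C)C=C | intermediate
5 | 2,4-dihydroxy-3-methylbenzaldehyde | O=Cc1ccc(O)c(C)c1O | starting material
6 | 2-hydroxy-3-methyl-4-[(triisopropylsilyl)oxy]benzaldehyde | O=Cc1ccc(O[Si](C(C)C)(C(C)C)C(C)C)c(C)c1O | intermediate
7 | 2-methoxy-3-methyl-4-[(triisopropylsilyl)oxy]benzaldehyde | O=Cc1ccc(O[Si](C(C)C)(C(C)C)C(C)C)c(C)c1OC | intermediate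
8 | 2-methoxy-3-methyl-4-[(triisopropylsilyl)oxy]phenyl formate | O=COc1ccc(O[Si](C(C)C)(C(C)C)C(C)C)c(C)c1OC | intermediate
9 | 2-methoxy-3-methyl-4-[(triisopropylsilyl)oxy]phenol | Oc1ccc(O[Si](C(C)C)(C(C)C)C(C)C)c(C)c1OC | intermediate
10 | [3-methoxy-4-(methoxymethoxy)-2-methylphenoxy]triisopropylsilane | COCOc1ccc(O[Si](C(C)C)(C(C)C)C(C)C)c(C)c1OC | intermediate
11 | {3-methoxy-2-(methoxymethoxy)-4-methyl-5-[(triisopropylsilyl)oxy]phenyl}lithium | COCOc1c([Li])cc(O[Si](C(C)C)(C(C)C)C(C)C)c(C)c1OC | intermediate
12 | {3-methoxy-2-(methoxymethoxy)-4-methyl-5-[(triisopropylsilyl)oxy]phenyl}zinc chloride | COCOc1c([Zn]Cl)cc(O[Si](C(C)C)(C(C)C)C(C)C)c(C)c1OC | intermediate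
13 | {3-methoxy-4-(methoxymethoxy)-2-methyl-5-[3-(2-methylbut-3-en-2-yloxy)prop-1-en-2-yl]phenoxy}triisopropylsilane | C=C(COC(C)(C)C=C)c1cc(O[Si](C(C)C)(C(C)C)C(C)C)c(C)c(OC)c1OCOC | intermediate
14 | angelic anhydride [(2Z)-2-methylbut-2-enoic anhydride] | C/C=C(/C)C(=O)OC(=O)/C(C)=C\C | starting material
15 | α-lithiated ether of 13 (lithium on the O–CH carbon, configuration set by the ligand) | C=C(C([Li])OC(C)(C)C=C)c1cc(O[Si](C(C)C)(C(C)C)C(C)C)c(C)c(OC)c1OCOC | intermediate
16 | lithium (3S)-2-[3-methoxy-2-(methoxymethoxy)-4-methyl-5-(triisopropylsilyloxy)phenyl]-6-methylhepta-1,5-dien-3-olate | C=C(c1cc(O[Si](C(C)C)(C(C)C)C(C)C)c(C)c(OC)c1OCOC)[C@H](CC=C(C)C)O[Li] | intermediate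
17 | (3S)-2-[3-methoxy-2-(methoxymethoxy)-4-methyl-5-(triisopropylsilyloxy)phenyl]-6-methylhepta-1,5-dien-3-yl (2Z)-2-methylbut-2-enoate | C=C(c1cc(O[Si](C(C)C)(C(C)C)C(C)C)c(C)c(OC)c1OCOC)[C@H](CC=C(C)C)OC(=O)/C(C)=C\C | intermediate
18 | tetrabutylammonium phenoxide of desilylated 17 | C=C(c1cc([O-])c(C)c(OC)c1OCOC)[C@H](CC=C(C)C)OC(=O)/C(C)=C\C.CCCC[N+](CCCC)(CCCC)CCCC | intermediate
19 | (3S)-2-[5-acetoxy-3-methoxy-2-(methoxymethoxy)-4-methylphenyl]-6-methylhepta-1,5-dien-3-yl (2Z)-2-methylbut-2-enoate | C=C(c1cc(OC(C)=O)c(C)c(OC)c1OCOC)[C@H](CC=C(C)C)OC(=O)/C(C)=C\C | intermediate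
20 | (3S)-2-(5-acetoxy-2-hydroxy-3-methoxy-4-methylphenyl)-6-methylhepta-1,5-dien-3-yl (2Z)-2-methylbut-2-enoate | C=C(c1cc(OC(C)=O)c(C)c(OC)c1O)[C@H](CC=C(C)C)OC(=O)/C(C)=C\C | target

**Step count**
Total: 9 steps. Longest linear sequence: 8 steps (5 → 20, steps 2–9); step 1 is a one-step side branch.

**Steps most likely to fail**

1. Step 7 (Proposed new method). The risk is insufficient discrimination of the two enantiotopic protons, because ligand-free, MOM-assisted deprotonation may compete with the ligand-bound base. Carbolithiation of the styrene or a [1,2]-shift could also lower the yield. The fallback uses known chemistry and sets the stereocentre by reagent-controlled reduction instead. Setting out from 13, the rearrangement is run without ligand (n-BuLi, THF, −78 °C); it passes through lithiated ether 15 and should give the racemic lithium alkoxide F1 and, after NH4Cl, the racemic alcohol 2-aryl-6-methylhepta-1,5-dien-3-ol F2. Dess–Martin periodinane/NaHCO3 oxidises F2 to the enone F3. Corey–Bakshi–Shibata reduction ((R)-Me-CBS, catecholborane, toluene, −78 °C, with the arylvinyl group as the large substituent) should give the (S)-alcohol F4. LiHMDS (THF, −78 °C) then forms lithium alkoxide 16, which is acylated with 14 and comes back to the route at 17.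

2. Step 6. The risk is that the vinylpalladium intermediate cyclises onto the pendant vinyl group (Heck-type 5-exo carbopalladation) or loses the allylic alkoxide before transmetalation. The fallback replaces the cross-coupling by acylation and olefination. Setting out from 10, lithiation as before gives 11, which is acylated with the Weinreb amide N-methoxy-N-methyl-2-[(2-methylbut-3-en-2-yl)oxy]acetamide F5 (made from sodium alkoxide 3 and 2-chloro-N-methoxy-N-methylacetamide, THF, 0 °C). The chelated tetrahedral lithium adduct F6 should collapse on work-up to the aryl ketone F7. Wittig methylenation (Ph3P=CH2, THF, 0 °C → rt) comes back to the route at 13.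

3. Step 9. The risk is acyl transfer from the aryl acetate to the thiol, or Lewis acid-promoted loss of that acetate, while the acetal is cleaved. The fallback changes the order of unmasking and installs the acetate last by steric differentiation of the free hydroquinone. Setting out from 17, the MOM acetal is cleaved first (ZnBr2, n-PrSH, CH2Cl2, 0 °C) to give the phenol F8. HF·pyridine (THF, 0 °C) removes the silyl group to give the hydroquinone F9. One equivalent of Ac2O with pyridine in CH2Cl2 at −20 °C should acetylate the less hindered hydroxyl (flanked by methyl and hydrogen) rather than the one flanked by methoxy and the branched side chain, which comes back to the route at 20.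

**Further compounds**
F1 | step 7 | racemic lithium 2-[3-methoxy-2-(methoxymethoxy)-4-methyl-5-(triisopropylsilyloxy)phenyl]-6-methylhepta-1,5-dien-3-olate | C=C(c1cc(O[Si](C(C)C)(C(C)C)C(C)C)c(C)c(OC)c1OCOC)C(CC=C(C)C)O[Li]
F2 | step 7 | racemic 2-[3-methoxy-2-(methoxymethoxy)-4-methyl-5-(triisopropylsilyloxy)phenyl]-6-methylhepta-1,5-dien-3-ol | C=C(c1cc(O[Si](C(C)C)(C(C)C)C(C)C)c(C)c(OC)c1OCOC)C(O)CC=C(C)C
F3 | step 7 | 2-[3-methoxy-2-(methoxymethoxy)-4-methyl-5-(triisopropylsilyloxy)phenyl]-6-methylhepta-1,5-dien-3-one | C=C(c1cc(O[Si](C(C)C)(C(C)C)C(C)C)c(C)c(OC)c1OCOC)C(=O)CC=C(C)C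
F4 | step 7 | (3S)-2-[3-methoxy-2-(methoxymethoxy)-4-methyl-5-(triisopropylsilyloxy)phenyl]-6-methylhepta-1,5-dien-3-ol | C=C(c1cc(O[Si](C(C)C)(C(C)C)C(C)C)c(C)c(OC)c1OCOC)[C@H](CC=C(C)C)O
F5 | step 6 | N-methoxy-N-methyl-2-[(2-methylbut-3-en-2-yl)oxy]acetamide | CON(C)C(=O)COC(C)(C)C=C
F6 | step 6 | lithium tetrahedral adduct of 11 and F5 | CON(C)C(O[Li])(COC(C)(C)C=C)c1cc(O[Si](C(C)C)(C(C)C)C(C)C)c(C)c(OC)c1OCOC
F7 | step 6 | 1-[3-methoxy-2-(methoxymethoxy)-4-methyl-5-(triisopropylsilyloxy)phenyl]-2-[(2-methylbut-3-en-2-yl)oxy]ethan-1-one | O=C(COC(C)(C)C=C)c1cc(O[Si](C(C)C)(C(C)C)C(C)C)c(C)c(OC)c1OCOC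
F8 | step 9 | (3S)-2-[2-hydroxy-3-methoxy-4-methyl-5-(triisopropylsilyloxy)phenyl]-6-methylhepta-1,5-dien-3-yl (2Z)-2-methylbut-2-enoate | C=C(c1cc(O[Si](C(C)C)(C(C)C)C(C)C)c(C)c(OC)c1O)[C@H](CC=C(C)C)OC(=O)/C(C)=C\C
F9 | step 9 | (3S)-2-(2,5-dihydroxy-3-methoxy-4-methylphenyl)-6-methylhepta-1,5-dien-3-yl (2Z)-2-methylbut-2-enoate | C=C(c1cc(O)c(C)c(OC)c1O)[C@H](CC=C(C)C)OC(=O)/C(C)=C\C
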